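## Structural features

Stephaflavone B is a biflavone: two 5-hydroxy-7-methoxyflavone units joined by one C–C bond between C3 of unit 1 (the unit with the free 4-hydroxyphenyl group at C2) and C6 of unit 2 (an acacetin 7-methyl ether core with a 4-methoxyphenyl group at C2). Each unit is a phloroglucinol-type ring A fused to a 4-pyranone ring C, with ring B attached at C2. The target has no stereocentre. Its only stereochemical feature is the hindered C3–C6'' axis, flanked by the C2 aryl group and C4 carbonyl of unit 1 and by the C5 hydroxyl and C7 methoxy group of unit 2, and no configuration is specified for it. Fragile points are the pyranone rings (opened by hot hydroxide or alkoxide), the electron-rich rings (attacked by strong electrophiles and oxidants), and three phenols that must be told apart from three methyl ethers; two of these phenols are chelated to a C4 carbonyl and one is free. The real difficulty is the crowded inter-unit bond, which is a poor candidate for cross-coupling or Friedel–Crafts chemistry, together with correct placement of every ring A oxygen. The key step uses ring A of unit 1: C8a carries the ring oxygen O1, its neighbour C4a carries the C4 acyl carbon, and the next atom C5 carries oxygen. This is the pattern produced when a 3-alkoxyaryne inserts into the C–O bond of a carboxylic acid (oxygen at the remote aryne carbon, acyl at the carbon next to the alkoxy group), so the inter-unit bond can be brought in ready-made on the acid.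

## Logic of the disconnections

22 to 21: the O–CH3 bonds at both C5 positions and the O–CH2Ph bond at the 4' oxygen of unit 1 are reconnected. Free phenols would add to the aryne and would blur the earlier alkylations, so all three stay masked until the end. The gain is that one reagent separates three hydroxyls from three methyl ethers in the last step. The demand is a Lewis acid that cleaves only ethers chelated to a carbonyl, plus the benzyl ether.

21 to 20: the C2=C3 double bond of unit 1 is taken back to the saturated C2–C3 bond. The reason is that the polar ring closure of the key step gives a flavanone. Both stereocentres of 20 are temporary, so no stereocontrol is needed. The demand is a dehydrogenation that tolerates a fully substituted C3 and electron-rich rings.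

20 to 10 and 18 (from 17), through 19: O1–C2 is cut first (retro-oxa-Michael) to give 19, then C4–C4a and O1–C8a are cut together. The whole of ring A of unit 1 then sits in a symmetrical C6 aryne, and the crowded C3–C6'' bond is already present in 10 as an ordinary sp2–sp2 bond of an acrylic acid. The biflavone is thereby reduced to one flavone with a three-carbon acid side chain and one small aryne precursor. The demands are that the carboxylate adds at the aryne carbon remote from the methoxy group and that the aryl anion transfers to the hindered acyl carbon faster than it is protonated.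

10 to 8 and 9: the Cα=Cβ bond is cut, a Perkin-type condensation in the forward sense. This places the future C2 aryl group and the future C3–C6'' bond on adjacent carbons by a simple condensation. The demand is enolisation of a methylene group flanked by a di-ortho-substituted ring.

8 to 7 to 6: the carboxyl carbon is traced to the internal alkene carbon of an allyl group, with loss of the terminal CH2. An allyl group is the easiest two-carbon handle to install regioselectively. The demand is an oxidant that cleaves a terminal alkene without touching the chromone double bond or the electron-rich rings.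

6 to 5 to 4 to 2 and 3, and 2 to 1: the C6–CH2 bond is cut by a retro-Claisen shift to the O-allyl ether, and the O–CH3 and O-allyl bonds are cut back to the phenols of 1. The shift has only one open ortho position, so attachment at C6 is certain, and 1 already contains the whole skeleton of unit 2. The demand is clean discrimination of the C7 hydroxyl from the chelated C5 hydroxyl in the first alkylation.

17 to 15 to 12 to 11: the S–O bond of the triflate, the C2–Si bond and the carbamate C–O bond are cut. 11 is symmetrical, so both ortho sites of the carbamate are the same and only one silyl arene can form by directed metalation. The demand is lithiation next to the carbamate rather than between the two methoxy groups.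

## Other disconnections considered

Alternative 1: The cut is in ring A of unit 2 at C4a–C5. Chalcone A1 is traced to pyrone A2, a 4-methoxy-2-pyrone with unit 1 at its C3 and a 2-oxo-4-arylbut-3-enyl chain at C6. In the forward step Mg(OMe)2 in methanol would open the lactone to a methyl ester, and the magnesium enolate of the side-chain methylene would close onto that ester and aromatise to A1.
- In favour: the step is mild and biomimetic, uses no oxidant or strong electrophile, and delivers the C5 and C8a oxygens of unit 2 as free phenols. On mildness and on protecting-group economy at unit 2 it is the better plan.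
- Against: the crowded inter-unit bond is moved, not avoided, because unit 1 C3 must first be joined to the pyrone C3 by coupling two hindered heteroaryl partners. A1 has two different hydroxyls ortho to the acyl group, and ring C of unit 2 must close through the unhindered one; closure through the other would attach the units through C8. An oxidative ring closure and a deprotection still follow.
- Comparison: the chosen plan is safer on regiochemistry, since the Claisen shift has one open position and aryne polarisation sets ring A of unit 1. Mechanistically the two are comparable polar acyl-transfer ring constructions. On step count the alternative is longer, because A2 needs a pyrone synthesis, a coupling and a side-chain acylation.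

Alternative 2: Four bonds of ring A of unit 2 are cut (C8–C8a, C5–C6, C7–C8, C4a–C5), giving diazoketone A4 and ynol ether A5. In the forward step, irradiation of A4 would give a pyranonyl ketene by Wolff rearrangement. [2+2] addition to A5, 4π ring opening, 6π ring closure and tautomerisation would then give phenol A3 (Danheiser benzannulation).
- In favour: it is the most convergent plan, with both units complete before they meet. The polarity of the ynol ether puts the hydroxyl ortho and the methoxy meta to the carbon carrying unit 1. The C5 hydroxyl of unit 2 appears free. The inter-unit bond is carried in on a slim alkyne, so it equals the chosen plan in avoiding a hindered coupling and is better in convergence and in needing only one deprotection afterwards.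
- Against: A5 is a push-pull alkyne conjugated to a chromone carbonyl, so it is less nucleophilic and easily hydrated. A4 needs diazomethane or diazo transfer on a base-sensitive pyranone. Pyranones and chromones absorb the same light and have photochemistry of their own. A vinylketene whose alkene belongs to an electron-poor pyranone has no close analogy.
- Comparison: structurally it builds unit 2 where the chosen plan builds unit 1. Mechanistically it is a pericyclic cascade with several untested links, against one polar cascade of a known type. The two multi-step precursors should make it longer overall.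

Alternative 3: The same two bonds of unit 1 are cut as in the chosen plan (C4–C4a and O1–C2), but ring A comes from phloroglucinol A8 and ring C from ketoester A7. Heating the two without solvent would give, by loss of ethanol, an acylketene (or an aryl ester) that acylates A8, and cyclodehydration would give biflavone A6.
- In favour: A8 is symmetrical, so there is no regiochemical question. The flavone oxidation level arrives directly, so no dehydrogenation is needed. The C5 hydroxyl of unit 1 is free, and the C7 hydroxyl can be methylated selectively because it is not chelated. A7 would be reached from 8 in two steps and no aryne precursor is needed, so this plan is about two steps shorter and is the better on step economy.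
- Against: the condensation needs roughly 240 °C, which endangers the benzyl ether and the ketoester (retro-Claisen cleavage, loss of the ester group). A ketoester with a di-ortho-substituted aryl group at the α-carbon is a poor substrate for this reaction. The competing closure to a coumarin is possible. The hindered ketone must be attacked twice, in acylation and in ring closure.
- Comparison: both plans keep the inter-unit bond intact and build ring C of unit 1 around it. The alternative is equal on regiochemical certainty and better on length. The chosen plan runs at lower temperature, with a charged intramolecular acyl transfer, and its later oxidation accepts every stereoisomer and the open-chain form.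

Key step: step 11

Remark on the chemistry: 20 is a racemate and its descriptors give relative configuration only; 22 has no stereocentre and its C3–C6'' axis is treated as unspecified. The silicon of 17 lies between the triflate and a methoxy group, and 10 has its two aryl groups cis (E); both are what the strategy requires, so no structure needed correction.

Improvements to the precursor design:
- The allyl group is cleaved with OsO4/NaIO4 and then NaClO2, not with RuO4 or ozone, which would attack the electron-rich rings.
- Unit 2 C5 stays a methyl ether, the smallest group next to the reacting acid, and is removed by the same reagent as the unit 1 C5 methyl ether.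
- The oxidation in step 12 is chosen so that both diastereomers of 20 and any uncyclised 19 converge on 21.

## Steps

Step 1
Reactants: 1 acacetin (5,7-dihydroxy-2-(4-methoxyphenyl)-4H-chromen-4-one)
Product: 2 5-hydroxy-7-methoxy-2-(4-methoxyphenyl)-4H-chromen-4-one
Conditions: MeI (1.1 equiv), K2CO3, acetone, rt to 40 °C
Reagents that add atoms: iodomethane, CI
Why: Williamson ether synthesis; the C7 hydroxyl is the more acidic, unchelated phenol, while the C5 hydroxyl is held in a hydrogen bond to C4=O and should stay free with one equivalent of MeI.

Step 2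
Reactants: 2 5-hydroxy-7-methoxy-2-(4-methoxyphenyl)-4H-chromen-4-one; 3 allyl bromide
Product: 4 7-methoxy-2-(4-methoxyphenyl)-5-(prop-2-en-1-yloxy)-4H-chromen-4-one
Conditions: allyl bromide (3 equiv), K2CO3, DMF, 60 °C
Reagents that add atoms: none
Why: Williamson ether synthesis under more forcing conditions; the chelated C5 phenoxide is the only nucleophile left and the allylic bromide is reactive enough to alkylate it.

Step 3
Reactants: 4 7-methoxy-2-(4-methoxyphenyl)-5-(prop-2-en-1-yloxy)-4H-chromen-4-one
Product: 5 5-hydroxy-7-methoxy-2-(4-methoxyphenyl)-6-(prop-2-en-1-yl)-4H-chromen-4-one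
Conditions: N,N-diethylaniline, 200 °C
Reagents that add atoms: none
Why: Aromatic Claisen rearrangement; the [3,3] shift can deliver the allyl group only to C6 because the other ortho position (C4a) is a ring-fusion carbon, and tautomerisation restores the chelated C5 phenol.

Step 4
Reactants: 5 5-hydroxy-7-methoxy-2-(4-methoxyphenyl)-6-(prop-2-en-1-yl)-4H-chromen-4-one
Product: 6 5,7-dimethoxy-2-(4-methoxyphenyl)-6-(prop-2-en-1-yl)-4H-chromen-4-one
Conditions: Me2SO4, K2CO3, acetone, reflux
Reagents that add atoms: dimethyl sulfate, COS(=O)(=O)OC
Why: Williamson-type O-methylation; hot dimethyl sulfate with K2CO3 is the standard way to methylate a chelated and flanked C5 hydroxyl of a flavone.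

Step 5
Reactants: 6 5,7-dimethoxy-2-(4-methoxyphenyl)-6-(prop-2-en-1-yl)-4H-chromen-4-one
Product: 7 [5,7-dimethoxy-2-(4-methoxyphenyl)-4-oxo-4H-chromen-6-yl]acetaldehyde
Conditions: OsO4 (2 mol%), NaIO4, 2,6-lutidine, dioxane/H2O, rt
Reagents that add atoms: osmium tetroxide (catalytic oxygen carrier), O=[Os](=O)(=O)=O; sodium periodate (terminal oxidant), [Na+].[O-]I(=O)(=O)=O
Why: Lemieux–Johnson oxidation; OsO4 dihydroxylates the terminal alkene much faster than the electron-poor C2=C3 bond of the chromone, NaIO4 cleaves the diol, and the electron-rich rings are left alone.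

Step 6
Reactants: 7 [5,7-dimethoxy-2-(4-methoxyphenyl)-4-oxo-4H-chromen-6-yl]acetaldehyde
Product: 8 [5,7-dimethoxy-2-(4-methoxyphenyl)-4-oxo-4H-chromen-6-yl]acetic acid
Conditions: NaClO2, NaH2PO4, 2-methylbut-2-ene, t-BuOH/THF/H2O, 0 °C to rt
Reagents that add atoms: sodium chlorite, [Na+].[O-]Cl=O
Why: Pinnick oxidation under buffered conditions; the alkene scavenger removes HOCl before it can chlorinate the electron-rich rings, and the aldehyde is used at once because arylacetaldehydes enolise and self-condense.

Step 7
Reactants: 8 [5,7-dimethoxy-2-(4-methoxyphenyl)-4-oxo-4H-chromen-6-yl]acetic acid; 9 4-(benzyloxy)benzaldehyde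
Product: 10 (E)-3-[4-(benzyloxy)phenyl]-2-[5,7-dimethoxy-2-(4-methoxyphenyl)-4-oxo-4H-chromen-6-yl]prop-2-enoic acid
Conditions: Ac2O, Et3N, 110 °C; then H2O, 60 °C, acidify
Reagents that add atoms: none
Why: Perkin (Oglialoro) condensation; the arylacetic acid is activated and enolised in Ac2O/Et3N, adds to the aldehyde and loses water, and the E acid with the two aryl groups cis is the usual thermodynamic product (the geometry has no consequence for step 11).

Step 8
Reactants: 11 3,5-dimethoxyphenol
Product: 12 3,5-dimethoxyphenyl N-(propan-2-yl)carbamate
Conditions: i-PrNCO, Et3N (cat.), CH2Cl2, rt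
Reagents that add atoms: isopropyl isocyanate, CC(C)N=C=O
Why: Base-catalysed addition of a phenol to an isocyanate; the N-monoalkyl carbamate is a strong director of ortho-metalation and can later be removed under mild E1cB conditions.

Step 9
Reactants: 12 3,5-dimethoxyphenyl N-(propan-2-yl)carbamate
Product: 15 3,5-dimethoxy-2-(trimethylsilyl)phenyl N-(propan-2-yl)carbamate, via N-silyl carbamate 13 (not isolated), via C-silylated N-silyl carbamate 14 (not isolated)
Conditions: TBSOTf, TMEDA, Et2O, 0 °C to rt; n-BuLi (2 equiv), TMEDA, −78 °C; TMSCl, −78 °C to rt; aq. NaHSO4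
Reagents that add atoms: chlorotrimethylsilane, C[Si](C)(C)Cl; tert-butyldimethylsilyl triflate (its atoms stay only in 13 and 14), CC(C)(C)[Si](C)(C)OS(=O)(=O)C(F)(F)F
Why: Directed ortho-metalation; N-silylation in the flask masks the N–H, n-BuLi/TMEDA removes the C2 proton that is activated by both the carbamate and the C3 methoxy group (the two ortho sites are equal by symmetry), TMSCl traps the aryllithium at −78 °C before an anionic Fries shift can occur, and aqueous acid removes the N-silyl group.

Step 10
Reactants: 15 3,5-dimethoxy-2-(trimethylsilyl)phenyl N-(propan-2-yl)carbamate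
Product: 17 3,5-dimethoxy-2-(trimethylsilyl)phenyl trifluoromethanesulfonate, via silylphenol 16 (not isolated)
Conditions: Et2NH, DBU, MeCN, 40 °C; then PhNTf2, rt
Reagents that add atoms: N-phenylbis(trifluoromethanesulfonimide), O=S(=O)(N(c1ccccc1)S(=O)(=O)C(F)(F)F)C(F)(F)F
Why: E1cB cleavage of the carbamate by DBU (the carbamoyl fragment ends as a urea with Et2NH) frees the phenoxide, which PhNTf2 triflates in the same flask; the mild fluoride-free conditions keep the C–Si bond.

Step 11
Reactants: 10 (E)-3-[4-(benzyloxy)phenyl]-2-[5,7-dimethoxy-2-(4-methoxyphenyl)-4-oxo-4H-chromen-6-yl]prop-2-enoic acid; 17 3,5-dimethoxy-2-(trimethylsilyl)phenyl trifluoromethanesulfonate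
Product: 20 rac-(2R,3S)-2-[4-(benzyloxy)phenyl]-3-[5,7-dimethoxy-2-(4-methoxyphenyl)-4-oxo-4H-chromen-6-yl]-5,7-dimethoxy-2,3-dihydro-4H-chromen-4-one (trans), via aryne 18 (not isolated), via hydroxychalcone 19 (not isolated)
Conditions: CsF (4 equiv), 17 (1.5 equiv, added in portions), THF, 125 °C, sealed tube
Reagents that add atoms: none
Why: Fluoride removes the silyl group of 17 and triflate leaves to give aryne 18, whose C3 methoxy group polarises and distorts the triple bond so that the caesium carboxylate of 10 adds through oxygen at C1, the carbon remote from that methoxy group, placing the aryl anion at C2 where the adjacent C–O bond stabilises it. The aryl anion then attacks the ester carbonyl through a four-membered alkoxide that opens to the ortho-acyl phenoxide 19; this is the known fluoride-induced insertion of arynes into the C–O bond of carboxylic acids, including its extension in which unsaturated acids go on to chromanones, applied here to a more hindered α-aryl acid. Ring C of unit 1 closes by 6-endo-trig oxa-Michael addition of the phenoxide oxygen (future O1) to the β-carbon (future C2), helped by the ortho methoxy group (future C5 substituent), which twists the enone out of plane and favours the closed form. C2 is set in this addition and C3 on protonation of the resulting enolate; because the addition is reversible and C3 can epimerise, both are under thermodynamic control and the trans isomer with both aryl groups pseudo-equatorial should prevail, as a racemate. The first selectivity needed is regiochemical (oxygen at future C8a, acyl at future C4a), and the C3 methoxy group of 18 secures it. The second is acyl transfer in preference to protonation of the aryl anion, which the aprotic medium, the high temperature and the masking of every phenol in 10 as a methyl or benzyl ether are meant to secure. Adding 17 in portions keeps the aryne concentration low so that phenoxide 19 cyclises instead of being arylated. Neither the diastereomer ratio nor complete ring closure matters, because step 12 converts both diastereomers and any 19 into 21.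

Step 12
Reactants: 20 rac-(2R,3S)-2-[4-(benzyloxy)phenyl]-3-[5,7-dimethoxy-2-(4-methoxyphenyl)-4-oxo-4H-chromen-6-yl]-5,7-dimethoxy-2,3-dihydro-4H-chromen-4-one
Product: 21 2-[4-(benzyloxy)phenyl]-3-[5,7-dimethoxy-2-(4-methoxyphenyl)-4-oxo-4H-chromen-6-yl]-5,7-dimethoxy-4H-chromen-4-one
Conditions: I2 (10 mol%), DMSO, 130 °C
Reagents that add atoms: none
Why: Iodine-catalysed dehydrogenation of a flavanone in DMSO (iodination at C3 through the enol, loss of HI to form C2=C3, reoxidation of HI by DMSO); the same conditions effect the oxidative cyclisation of 2'-hydroxychalcones, so both stereocentres are erased and all material from step 11 converges.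

Step 13
Reactants: 21 2-[4-(benzyloxy)phenyl]-3-[5,7-dimethoxy-2-(4-methoxyphenyl)-4-oxo-4H-chromen-6-yl]-5,7-dimethoxy-4H-chromen-4-one
Product: 22 stephaflavone B
Conditions: BCl3 (excess), C6HMe5, CH2Cl2, −78 °C to 0 °C; then MeOH/H2O
Reagents that add atoms: none
Why: Chelation-controlled ether cleavage; BCl3 bridges each C4 carbonyl and its peri C5 methoxy oxygen so that chloride removes only these two methyl groups while the C7 and 4' methyl ethers survive, and the benzyl ether is cleaved at low temperature with pentamethylbenzene trapping the benzyl cation before it can alkylate the electron-rich rings.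

## Compound list

1 | acacetin (5,7-dihydroxy-2-(4-methoxyphenyl)-4H-chromen-4-one) | COc1ccc(-c2cc(=O)c3c(O)cc(O)cc3o2)cc1 | starting material
2 | 5-hydroxy-7-methoxy-2-(4-methoxyphenyl)-4H-chromen-4-one | COc1ccc(-c2cc(=O)c3c(O)cc(OC)cc3o2)cc1 | intermediate
3 | allyl bromide | C=CCBr | starting material
4 | 7-methoxy-2-(4-methoxyphenyl)-5-(prop-2-en-1-yloxy)-4H-chromen-4-one | COc1ccc(-c2cc(=O)c3c(OCC=C)cc(OC)cc3o2)cc1 | intermediate
5 | 5-hydroxy-7-methoxy-2-(4-methoxyphenyl)-6-(prop-2-en-1-yl)-4H-chromen-4-one | COc1ccc(-c2cc(=O)c3c(O)c(CC=C)c(OC)cc3o2)cc1 | intermediate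
6 | 5,7-dimethoxy-2-(4-methoxyphenyl)-6-(prop-2-en-1-yl)-4H-chromen-4-one | COc1ccc(-c2cc(=O)c3c(OC)c(CC=C)c(OC)cc3o2)cc1 | intermediate
7 | [5,7-dimethoxy-2-(4-methoxyphenyl)-4-oxo-4H-chromen-6-yl]acetaldehyde | COc1ccc(-c2cc(=O)c3c(OC)c(CC=O)c(OC)cc3o2)cc1 | intermediate
8 | [5,7-dimethoxy-2-(4-methoxyphenyl)-4-oxo-4H-chromen-6-yl]acetic acid | COc1ccc(-c2cc(=O)c3c(OC)c(CC(=O)O)c(OC)cc3o2)cc1 | intermediate
9 | 4-(benzyloxy)benzaldehyde | O=Cc1ccc(OCc2ccccc2)cc1 | starting material
10 | (E)-3-[4-(benzyloxy)phenyl]-2-[5,7-dimethoxy-2-(4-methoxyphenyl)-4-oxo-4H-chromen-6-yl]prop-2-enoic acid | OC(=O)/C(=C/c1ccc(OCc2ccccc2)cc1)c1c(OC)cc2oc(-c3ccc(OC)cc3)cc(=O)c2c1OC | intermediate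
11 | 3,5-dimethoxyphenol | COc1cc(O)cc(OC)c1 | starting material
12 | 3,5-dimethoxyphenyl N-(propan-2-yl)carbamate | COc1cc(OC)cc(OC(=O)NC(C)C)c1 | intermediate
13 | 3,5-dimethoxyphenyl N-(tert-butyldimethylsilyl)-N-(propan-2-yl)carbamate | COc1cc(OC)cc(OC(=O)N(C(C)C)[Si](C)(C)C(C)(C)C)c1 | intermediate (not isolated)
14 | 3,5-dimethoxy-2-(trimethylsilyl)phenyl N-(tert-butyldimethylsilyl)-N-(propan-2-yl)carbamate | COc1cc(OC)c([Si](C)(C)C)c(OC(=O)N(C(C)C)[Si](C)(C)C(C)(C)C)c1 | intermediate (not isolated)
15 | 3,5-dimethoxy-2-(trimethylsilyl)phenyl N-(propan-2-yl)carbamate | COc1cc(OC)c([Si](C)(C)C)c(OC(=O)NC(C)C)c1 | intermediate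
16 | 3,5-dimethoxy-2-(trimethylsilyl)phenol (formed as its DBU salt) | COc1cc(O)c([Si](C)(C)C)c(OC)c1 | intermediate (not isolated)
17 | 3,5-dimethoxy-2-(trimethylsilyl)phenyl trifluoromethanesulfonate | COc1cc(OC)c([Si](C)(C)C)c(OS(=O)(=O)C(F)(F)F)c1 | intermediate
18 | 3,5-dimethoxybenzyne (1,2-didehydro-3,5-dimethoxybenzene) | COC1=CC(OC)=CC#C1 | intermediate (not isolated)
19 | (E)-3-[4-(benzyloxy)phenyl]-2-[5,7-dimethoxy-2-(4-methoxyphenyl)-4-oxo-4H-chromen-6-yl]-1-(2-hydroxy-4,6-dimethoxyphenyl)prop-2-en-1-one | O=C(c1c(O)cc(OC)cc1OC)/C(=C/c1ccc(OCc2ccccc2)cc1)c1c(OC)cc2oc(-c3ccc(OC)cc3)cc(=O)c2c1OC | intermediate (not isolated)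
20 | rac-(2R,3S)-2-[4-(benzyloxy)phenyl]-3-[5,7-dimethoxy-2-(4-methoxyphenyl)-4-oxo-4H-chromen-6-yl]-5,7-dimethoxy-2,3-dihydro-4H-chromen-4-one (trans; racemate, relative configuration drawn) | O=C1[C@@H](c2c(OC)cc3oc(-c4ccc(OC)cc4)cc(=O)c3c2OC)[C@H](c2ccc(OCc3ccccc3)cc2)Oc2cc(OC)cc(OC)c21 | intermediate
21 | 2-[4-(benzyloxy)phenyl]-3-[5,7-dimethoxy-2-(4-methoxyphenyl)-4-oxo-4H-chromen-6-yl]-5,7-dimethoxy-4H-chromen-4-one | COc1ccc(-c2cc(=O)c3c(OC)c(-c4c(-c5ccc(OCc6ccccc6)cc5)oc5cc(OC)cc(OC)c5c4=O)c(OC)cc3o2)cc1 | intermediate
22 | stephaflavone B | COc1ccc(-c2cc(=O)c3c(O)c(-c4c(-c5ccc(O)cc5)oc5cc(OC)cc(O)c5c4=O)c(OC)cc3o2)cc1 | target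

## Step count and least certain steps

Total: 13 steps. Longest linear sequence: 10 steps (steps 1 to 7, then 11, 12 and 13, from 1 to 22). The aryne precursor branch (steps 8 to 10) joins at step 11.

Step 11 (key step). The most likely failure is protonation of the aryl anion before it reaches the acyl carbon, which would stop the sequence at simple O-arylation of the carboxylate. The acyl carbon is shielded by the di-ortho-substituted α-aryl group, and the anion itself sits between a methoxy group and the ester oxygen. A second risk is arylation of the phenoxide by further aryne before ring closure. Fallback with known chemistry: start from 8 and 11 and heat them in BF3·OEt2 (Friedel–Crafts acylation ortho to the hydroxyl) to give the deoxybenzoin 1-(2-hydroxy-4,6-dimethoxyphenyl)-2-[5,7-dimethoxy-2-(4-methoxyphenyl)-4-oxo-4H-chromen-6-yl]ethan-1-one F1. Condensation of F1 with 9 (piperidine, EtOH, reflux) passes through 19 and closes to 20, where the route is rejoined.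

Step 7. Enolisation and condensation at the crowded methylene of 8 with an electron-rich aldehyde may be slow, and prolonged heating invites decarboxylation of the product. Fallback: start from 8 and make the methyl ester, methyl [5,7-dimethoxy-2-(4-methoxyphenyl)-4-oxo-4H-chromen-6-yl]acetate F2 (MeI, K2CO3, DMF). Add its lithium enolate (LiN(SiMe3)2, THF, −78 °C) to 9 to give the aldol, methyl 3-[4-(benzyloxy)phenyl]-3-hydroxy-2-[5,7-dimethoxy-2-(4-methoxyphenyl)-4-oxo-4H-chromen-6-yl]propanoate F3. Dehydrate it (TsOH, toluene, reflux) to methyl (E)-3-[4-(benzyloxy)phenyl]-2-[5,7-dimethoxy-2-(4-methoxyphenyl)-4-oxo-4H-chromen-6-yl]prop-2-enoate F4, and hydrolyse (LiOH, THF/H2O) to return to 10. Either alkene geometry would serve in step 11.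

Step 9. Metalation may occur partly at C4 between the two methoxy groups, or the carbamoyl group may migrate to carbon (anionic Fries shift) if the aryllithium warms before it is trapped. Fallback: start from 11 and brominate (NBS, CH2Cl2, −78 °C) to 2-bromo-3,5-dimethoxyphenol F5, separated from its 4-bromo isomer. Silylate (HMDS, THF, 70 °C) to (2-bromo-3,5-dimethoxyphenoxy)trimethylsilane F6. Treat with n-BuLi (THF, −78 °C; bromine–lithium exchange and O-to-C silyl shift to the lithium salt of 16), then Tf2O, to rejoin the route at 17.

Step 12. Iodination of the electron-rich rings may compete, or elimination at the fully substituted C3 may stall. Fallback: start from 20, form the enolate (LiN(SiMe3)2, THF, −78 °C) and trap it with PhSeCl on the face away from the C2 aryl group. This gives 2-[4-(benzyloxy)phenyl]-3-[5,7-dimethoxy-2-(4-methoxyphenyl)-4-oxo-4H-chromen-6-yl]-5,7-dimethoxy-3-(phenylselanyl)-2,3-dihydro-4H-chromen-4-one F7, with selenium cis to H2. Oxidation (H2O2, CH2Cl2/pyridine, 0 °C) and syn elimination of the selenoxide lead back to 21.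

Step 13. Cleavage of the flanked C5 methyl ether of unit 2 may be incomplete, a non-chelated methyl ether may be lost on long exposure, or the benzyl cation may alkylate a ring. Fallback: separate the two tasks. Start from 21 and hydrogenolyse (H2, Pd/C, EtOAc/THF, rt) to 2-(4-hydroxyphenyl)-3-[5,7-dimethoxy-2-(4-methoxyphenyl)-4-oxo-4H-chromen-6-yl]-5,7-dimethoxy-4H-chromen-4-one F8. Then remove only the two chelated methyl groups (BCl3, CH2Cl2, 0 °C) to arrive at 22.

## Further compounds

F1 | step 11 | 1-(2-hydroxy-4,6-dimethoxyphenyl)-2-[5,7-dimethoxy-2-(4-methoxyphenyl)-4-oxo-4H-chromen-6-yl]ethan-1-one | O=C(Cc1c(OC)cc2oc(-c3ccc(OC)cc3)cc(=O)c2c1OC)c1c(O)cc(OC)cc1OC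
F2 | step 7 | methyl [5,7-dimethoxy-2-(4-methoxyphenyl)-4-oxo-4H-chromen-6-yl]acetate | COC(=O)Cc1c(OC)cc2oc(-c3ccc(OC)cc3)cc(=O)c2c1OC
F3 | step 7 | methyl 3-[4-(benzyloxy)phenyl]-3-hydroxy-2-[5,7-dimethoxy-2-(4-methoxyphenyl)-4-oxo-4H-chromen-6-yl]propanoate (mixture of racemic diastereomers, no configuration assigned) | COC(=O)C(C(O)c1ccc(OCc2ccccc2)cc1)c1c(OC)cc2oc(-c3ccc(OC)cc3)cc(=O)c2c1OC
F4 | step 7 | methyl (E)-3-[4-(benzyloxy)phenyl]-2-[5,7-dimethoxy-2-(4-methoxyphenyl)-4-oxo-4H-chromen-6-yl]prop-2-enoate | COC(=O)/C(=C/c1ccc(OCc2ccccc2)cc1)c1c(OC)cc2oc(-c3ccc(OC)cc3)cc(=O)c2c1OC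
F5 | step 9 | 2-bromo-3,5-dimethoxyphenol | COc1cc(O)c(Br)c(OC)c1
F6 | step 9 | (2-bromo-3,5-dimethoxyphenoxy)trimethylsilane | COc1cc(O[Si](C)(C)C)c(Br)c(OC)c1
F7 | step 12 | 2-[4-(benzyloxy)phenyl]-3-[5,7-dimethoxy-2-(4-methoxyphenyl)-4-oxo-4H-chromen-6-yl]-5,7-dimethoxy-3-(phenylselanyl)-2,3-dihydro-4H-chromen-4-one (racemate, selenium cis to H2) | O=C1[C@]([Se]c2ccccc2)(c2c(OC)cc3oc(-c4ccc(OC)cc4)cc(=O)c3c2OC)[C@H](c2ccc(OCc3ccccc3)cc2)Oc2cc(OC)cc(OC)c21
F8 | step 13 | 2-(4-hydroxyphenyl)-3-[5,7-dimethoxy-2-(4-methoxyphenyl)-4-oxo-4H-chromen-6-yl]-5,7-dimethoxy-4H-chromen-4-one | COc1ccc(-c2cc(=O)c3c(OC)c(-c4c(-c5ccc(O)cc5)oc5cc(OC)cc(OC)c5c4=O)c(OC)cc3o2)cc1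
A1 | alternative 1 | (E)-1-{3-[2-(4-(benzyloxy)phenyl)-5,7-dimethoxy-4-oxo-4H-chromen-3-yl]-2,6-dihydroxy-4-methoxyphenyl}-3-(4-methoxyphenyl)prop-2-en-1-one | COc1cc(O)c(C(=O)/C=C/c2ccc(OC)cc2)c(O)c1-c3c(-c4ccc(OCc5ccccc5)cc4)oc4cc(OC)cc(OC)c4c3=O
A2 | alternative 1 | 3-[2-(4-(benzyloxy)phenyl)-5,7-dimethoxy-4-oxo-4H-chromen-3-yl]-4-methoxy-6-[(E)-4-(4-methoxyphenyl)-2-oxobut-3-en-1-yl]-2H-pyran-2-one | COC1=C(c2c(-c3ccc(OCc4ccccc4)cc3)oc3cc(OC)cc(OC)c3c2=O)C(=O)OC(CC(=O)/C=C/c2ccc(OC)cc2)=C1
A3 | alternative 2 | 2-[4-(benzyloxy)phenyl]-3-[5-hydroxy-7-methoxy-2-(4-methoxyphenyl)-4-oxo-4H-chromen-6-yl]-5,7-dimethoxy-4H-chromen-4-one | COc1ccc(-c2cc(=O)c3c(O)c(-c4c(-c5ccc(OCc6ccccc6)cc5)oc5cc(OC)cc(OC)c5c4=O)c(OC)cc3o2)cc1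
A4 | alternative 2 | 2-(diazoacetyl)-6-(4-methoxyphenyl)-4H-pyran-4-one | COc1ccc(-c2cc(=O)cc(C(=O)C=[N+]=[N-])o2)cc1
A5 | alternative 2 | 2-[4-(benzyloxy)phenyl]-5,7-dimethoxy-3-(methoxyethynyl)-4H-chromen-4-one | COC#Cc1c(-c2ccc(OCc3ccccc3)cc2)oc2cc(OC)cc(OC)c2c1=O
A6 | alternative 3 | 2-[4-(benzyloxy)phenyl]-3-[5,7-dimethoxy-2-(4-methoxyphenyl)-4-oxo-4H-chromen-6-yl]-5,7-dihydroxy-4H-chromen-4-one | COc1ccc(-c2cc(=O)c3c(OC)c(-c4c(-c5ccc(OCc6ccccc6)cc5)oc5cc(O)cc(O)c5c4=O)c(OC)cc3o2)cc1
A7 | alternative 3 | ethyl 3-[4-(benzyloxy)phenyl]-2-[5,7-dimethoxy-2-(4-methoxyphenyl)-4-oxo-4H-chromen-6-yl]-3-oxopropanoate (racemate) | CCOC(=O)C(C(=O)c1ccc(OCc2ccccc2)cc1)c1c(OC)cc2oc(-c3ccc(OC)cc3)cc(=O)c2c1OC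
A8 | alternative 3 | phloroglucinol (benzene-1,3,5-triol) | Oc1cc(O)cc(O)c1
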